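0.250 was the number I began from: in 5.0 s, the forward step from intermediate B to product, at 0.050 s⁻¹, had time for a quarter of one turnover.

| flask | substrate | capture agent | time |
|---|---|---|---|
| epsilon | 2.0 mM | 0.200 mM | 5.0 s |
| gamma | 2.0 mM | 0.600 mM | 5.0 s |
| eta | 2.0 mM | 2.00 mM | 5.0 s |
| theta | 2.0 mM | 6.00 mM | 5.0 s |
| zeta | 2.0 mM | 20.0 mM | 5.0 s |

    substrate → intermediate A (k1 = 0.48 s⁻¹)
    intermediate A → intermediate B (k2 = 0.45 s⁻¹)
    intermediate B ⇌ product (K3 = 0.36, k3 = 0.050 s⁻¹)
    intermediate B + capture agent → trapped intermediate (k4 = 44 M⁻¹ s⁻¹)

1. amount of product at the end, in percent of the substrate charged for epsilon, gamma, eta, theta, zeta, in this order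
2. how the row runs (falls all the way / rises all the way / hardly changes / falls, then rises / rises, then falls)

- "hardly changes" means that all values lie within two and a half points (for a concentration: within two and a half percent of the largest)
- run time (epsilon): 5.0 s

First I asked whether intermediate B would be there to turn over. Substrate and intermediate A had half-lives of 1.4 s and 1.5 s by their own steps, both shorter than the run, so intermediate B would build up within it. Neither of those steps contains the capture agent, so I expected the same supply of intermediate B in each flask.

Next I asked what the capture agent could take from that supply. I treated capture as pseudo-first-order, with the capture agent held at its charge. It then made 0.0440 turnovers in epsilon and 4.40 in zeta.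

Dividing the counts gave 5.68 for epsilon and 0.0568 for zeta. This was the quantity I carried: the branching ratio r, the forward turnovers of intermediate B to product per turnover of capture. On this count, the forward step to product was to outrun capture in epsilon, and capture was to outrun it in zeta. Since r shrinks as the capture agent charge grows, I committed to a row that falls all the way, but I put no figures on it.

The forecast did give figures: 6.1 %, 5.9 %, 5.4 %, 4.3 % and 2.3 %, with the shape "falls all the way". It said that the row “falls steadily, slightly at first and strongly at high capture agent”.

The flask gave 6.06 %, 5.90 %, 5.40 %, 4.28 % and 2.28 %, and the row falls all the way. In epsilon, the forward rate to product stood over the capture rate by a factor of 5.7 at 1.26 s and of 6.5 at 5.00 s, while r of 5.68 divided by the 88 % of its charge of capture agent left at 5.00 s gives 6.45. In zeta, where r reckoned at the charge is 0.0568, the flask held 2.28 % product against 50.4 % trapped intermediate at 5.00 s, a standing ratio of 0.0452.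

The numbers were drawn at random within sensible limits; no experiment stands behind them.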